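## Retrosynthetic overview

1. The target is a 12-acetoxy-10-chloro cross-conjugated cyclopentenone prostanoid methyl ester (prostanoid numbering: C1 = ester carbon, ring = C8–C12, C20 = terminal methyl). The last operations are desilylation and acetylation of the tertiary C12 oxygen.
2. The only ring is closed last by cutting C8–C9 and C10=C11 together. This gives the acyclic aldehyde–stannane 18 (C11–C12–C8 with both side chains) and the two-carbon unit C9–C10 as 2-chloro-2-(diethoxyphosphoryl)acetyl chloride 21. Forward, an acyl Stille coupling and an intramolecular Horner–Wadsworth–Emmons olefination run in one flask.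
3. Enabling feature: the quaternary carbinol C12 of the five-membered ring is flanked by ring atom C11 (a formyl group with no α-hydrogen) and ring atom C8 (an alkenyl–tin carbon with tin cis to C6). The other two ring atoms, C9 and C10, form a contiguous O=C–C(Cl) unit. Retentive acylation at C8 therefore fixes the 7Z exocyclic alkene, and the olefination delivers the chloro-enone.
4. Stannane 18 comes from hydroxyl-directed trans-hydrostannation of enyne 14, which is made by Sonogashira coupling of alkyne diol 10 with iodide 13.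
5. C12 is set by Sharpless epoxidation of the 2-alkynylallyl alcohol 3 and opening of the epoxide CH2 with a heptynylalane. Lindlar reduction gives the 14Z alkene.

Key step: step 13

Remark: the facial sense of the epoxidation in step 2 is assumed to follow that of allyl and 2-methylallyl alcohol, where L-(+)-tartrate gives the (S)-glycidols.

## Route

Step 1
Reactants: 1 2-bromoprop-2-en-1-ol; 2 ethynyltri(propan-2-yl)silane
Product: 3 2-methylidene-4-[tri(propan-2-yl)silyl]but-3-yn-1-ol
Conditions: PdCl2(PPh3)2 (2 mol %), CuI (4 mol %), i-Pr2NH, THF, rt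
Reagents that add atoms: none
Why: Sonogashira coupling of a vinyl bromide with a terminal alkyne, which tolerates the free allylic alcohol and creates no stereocentre.

Step 2
Reactants: 3 2-methylidene-4-[tri(propan-2-yl)silyl]but-3-yn-1-ol
Product: 4 [(2S)-2-{[tri(propan-2-yl)silyl]ethynyl}oxiran-2-yl]methanol
Conditions: Ti(OiPr)4 (10 mol %), L-(+)-diisopropyl tartrate (12 mol %), t-BuOOH, 4 Å molecular sieves, CH2Cl2, −20 °C
Reagents that add atoms: tert-butyl hydroperoxide, CC(C)(C)OO
Why: Sharpless asymmetric epoxidation, in which the titanium-bound allylic alkoxide receives the peroxide oxygen on the alkene face selected by L-(+)-tartrate, so that the future C12 centre should be set as S (the alkynyl group ranks lowest).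

Step 3
Reactants: 5 hept-1-yne; 4 [(2S)-2-{[tri(propan-2-yl)silyl]ethynyl}oxiran-2-yl]methanol
Product: 8 (2S)-2-{[tri(propan-2-yl)silyl]ethynyl}dec-4-yne-1,2-diol, via hept-1-ynyllithium 6 (not isolated), via diethyl(hept-1-ynyl)alane 7 (not isolated)
Conditions: 5, n-BuLi, toluene, 0 °C; Et2AlCl, 0 °C; then 4, 0 °C to rt; aqueous Rochelle salt work-up
Reagents that add atoms: none
Why: Hydroxyl-directed opening of a 2,3-epoxy alcohol by an alkynylalane, in which the aluminium alkoxide should deliver the alkynyl group to the unsubstituted epoxide CH2 in an SN2 process, leaving the C–O bond at the quaternary carbon (and its configuration) untouched.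

Step 4
Reactants: 8 (2S)-2-{[tri(propan-2-yl)silyl]ethynyl}dec-4-yne-1,2-diol
Product: 9 (2S,4Z)-2-{[tri(propan-2-yl)silyl]ethynyl}dec-4-ene-1,2-diol
Conditions: H2 (1 atm), Pd on CaCO3 poisoned with Pb(OAc)2, quinoline, EtOAc, rt
Reagents that add atoms: none
Why: Lindlar semi-hydrogenation, whose syn addition of hydrogen to the unhindered dialkyl alkyne should give the Z alkene while the silyl-capped alkyne on the quaternary carbon is too hindered to react.

Step 5
Reactants: 9 (2S,4Z)-2-{[tri(propan-2-yl)silyl]ethynyl}dec-4-ene-1,2-diol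
Product: 10 (2S,4Z)-2-ethynyldec-4-ene-1,2-diol
Conditions: Bu4NF, THF, 0 °C to rt
Reagents that add atoms: none
Why: Fluoride-induced protodesilylation of an alkynylsilane, to which the diol and the alkene are inert.

Step 6
Reactants: 11 methyl hex-5-ynoate
Product: 13 methyl (5E)-6-iodohex-5-enoate, via alkenylzirconocene chloride 12 (not isolated)
Conditions: Cp2Zr(H)Cl, THF, rt; then I2, 0 °C
Reagents that add atoms: iodine, II
Why: Hydrozirconation (syn, terminal metal) followed by iodinolysis with retention should give the E iodide, the alkyne reacting much faster than the ester with Cp2Zr(H)Cl.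

Step 7
Reactants: 10 (2S,4Z)-2-ethynyldec-4-ene-1,2-diol; 13 methyl (5E)-6-iodohex-5-enoate
Product: 14 methyl (5E,9S,11Z)-9-hydroxy-9-(hydroxymethyl)heptadeca-5,11-dien-7-ynoate
Conditions: Pd(PPh3)4 (3 mol %), CuI (6 mol %), Et3N, THF, rt
Reagents that add atoms: none
Why: Sonogashira coupling, which proceeds with retention of the E iodide geometry and tolerates free hydroxyl groups and the ester.

Step 8
Reactants: 14 methyl (5E,9S,11Z)-9-hydroxy-9-(hydroxymethyl)heptadeca-5,11-dien-7-ynoate
Product: 15 methyl (5E,7Z,9R,11Z)-9-hydroxy-9-(hydroxymethyl)-8-(tributylstannyl)heptadeca-5,7,11-trienoate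
Conditions: [Cp*RuCl]4 (2.5 mol %), Bu3SnH (1.1 equiv, slow addition), CH2Cl2, rt; chromatography on Et3N-deactivated silica
Reagents that add atoms: tributylstannane, CCCC[SnH](CCCC)CCCC
Why: Ruthenium-catalysed trans-hydrostannation, in which hydrogen bonding of the propargylic hydroxyl to the chloride ligand should steer tin to the alkyne carbon next to the carbinol and the anti addition places tin cis to C6, the arrangement that later becomes 7Z (the descriptor at the carbinol changes to R only because tin raises the rank of C8).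

Step 9
Reactants: 15 methyl (5E,7Z,9R,11Z)-9-hydroxy-9-(hydroxymethyl)-8-(tributylstannyl)heptadeca-5,7,11-trienoate
Product: 16 methyl (5E,7Z,9R,11Z)-8-(tributylstannyl)-9-[(triethylsilyl)oxy]-9-{[(triethylsilyl)oxy]methyl}heptadeca-5,7,11-trienoate
Conditions: Et3SiOTf (2.5 equiv), 2,6-lutidine, CH2Cl2, −78 to 0 °C
Reagents that add atoms: triethylsilyl trifluoromethanesulfonate, CC[Si](CC)(CC)OS(=O)(=O)C(F)(F)F
Why: Silylation with a silyl triflate, which is reactive enough for the hindered tertiary alcohol, under buffered conditions that should not protodestannylate the alkenylstannane.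

Step 10
Reactants: 16 methyl (5E,7Z,9R,11Z)-8-(tributylstannyl)-9-[(triethylsilyl)oxy]-9-{[(triethylsilyl)oxy]methyl}heptadeca-5,7,11-trienoate
Product: 18 methyl (5E,7Z,9R,11Z)-9-formyl-8-(tributylstannyl)-9-[(triethylsilyl)oxy]heptadeca-5,7,11-trienoate, via alkoxysulfonium chloride 17 (not isolated)
Conditions: (COCl)2, DMSO, CH2Cl2, −78 to −30 °C; then Et3N, −78 °C to rt
Reagents that add atoms: none
Why: Swern oxidation with in situ cleavage of a primary triethylsilyl ether, in which only the unhindered primary silyl ether is attacked by the chlorosulfonium salt and oxidised while the tertiary silyl ether survives, and the aldehyde formed has no α-hydrogen.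

Step 11
Reactants: 19 ethyl 2-chloro-2-(diethoxyphosphoryl)acetate
Product: 20 2-chloro-2-(diethoxyphosphoryl)acetic acid
Conditions: NaOH (1.05 equiv), EtOH/H2O, 0 °C to rt; then HCl to pH 1, extraction
Reagents that add atoms: sodium hydroxide, [Na+].[OH-]
Why: Saponification, which should be selective because the carboxylic ester is far more electrophilic than the two phosphonate esters.

Step 12
Reactants: 20 2-chloro-2-(diethoxyphosphoryl)acetic acid
Product: 21 2-chloro-2-(diethoxyphosphoryl)acetyl chloride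
Conditions: (COCl)2, DMF (cat.), CH2Cl2, 0 °C to rt; concentrated and used crude
Reagents that add atoms: oxalyl chloride, ClC(=O)C(=O)Cl
Why: Acid chloride formation with oxalyl chloride and catalytic DMF under base-free conditions, which avoids ketene formation from the acidic α-position.

Step 13
Reactants: 18 methyl (5E,7Z,9R,11Z)-9-formyl-8-(tributylstannyl)-9-[(triethylsilyl)oxy]heptadeca-5,7,11-trienoate; 21 2-chloro-2-(diethoxyphosphoryl)acetyl chloride
Product: 23 methyl (5E,7Z)-7-[(5R)-3-chloro-5-[(2Z)-oct-2-en-1-yl]-2-oxo-5-[(triethylsilyl)oxy]cyclopent-3-en-1-ylidene]hept-5-enoate, via keto phosphonate 22 (not isolated)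
Conditions: 21 (1.3 equiv), Pd2(dba)3 (5 mol %), AsPh3 (20 mol %), CuI (10 mol %), THF, 45 °C, dark; then LiCl, i-Pr2NEt, MeCN, 0 °C to rt
Reagents that add atoms: none
Why: Zerovalent palladium should insert into the acid chloride 21, the alkenylstannane transmetalates (assisted by CuI) and reductive elimination forms the C8–C9 bond with retention to give keto phosphonate 22, after which LiCl and i-Pr2NEt deprotonate the doubly activated C10–H, the phosphonate carbanion adds to the C11 formyl group and syn-elimination of diethyl phosphate forms the C10=C11 bond. The closest known reactions are the acyl Stille coupling and the intramolecular Horner–Wadsworth–Emmons olefination under Masamune–Roush conditions, the latter being the standard closure of keto phosphonates onto a 1,4-related carbonyl group to give cyclopentenones and the standard route from α-chloro phosphonates to α-chloro enones. The five-membered ring closes in the olefination event, formally a 5-(enolendo)-exo-trig attack of C10 on C11, the same mode by which 1,4-dicarbonyl compounds give cyclopentenones. No new stereocentre is formed: the quaternary C12 is not involved, the 7Z geometry follows from retention at the alkenyl–tin carbon, and the ring C10=C11 bond can only be cis. The step needs chemoselective acylation at tin beside a free aldehyde and a single condensation mode, which are secured because the C11 aldehyde has no α-hydrogen, C10 is the only acidic position of 22, the phosphoryl group diverts the chloro-aldolate to the alkene instead of a Darzens epoxide, and the tertiary silyl ether (unlike an acetate) cannot ionise with palladium or eliminate next to tin.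

Step 14
Reactants: 23 methyl (5E,7Z)-7-[(5R)-3-chloro-5-[(2Z)-oct-2-en-1-yl]-2-oxo-5-[(triethylsilyl)oxy]cyclopent-3-en-1-ylidene]hept-5-enoate
Product: 24 methyl (5E,7Z)-7-[(5R)-3-chloro-5-hydroxy-5-[(2Z)-oct-2-en-1-yl]-2-oxocyclopent-3-en-1-ylidene]hept-5-enoate
Conditions: HF·pyridine, pyridine, THF, 0 °C to rt, dark
Reagents that add atoms: none
Why: Fluoride cleavage of the tertiary triethylsilyl ether under buffered, non-basic conditions that the base-sensitive cross-conjugated chlorodienone should tolerate.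

Step 15
Reactants: 24 methyl (5E,7Z)-7-[(5R)-3-chloro-5-hydroxy-5-[(2Z)-oct-2-en-1-yl]-2-oxocyclopent-3-en-1-ylidene]hept-5-enoate
Product: 25 methyl (5E,7Z)-7-[(5R)-5-(acetyloxy)-3-chloro-5-[(2Z)-oct-2-en-1-yl]-2-oxocyclopent-3-en-1-ylidene]hept-5-enoate
Conditions: Ac2O, DMAP (cat.), Et3N, CH2Cl2, 0 °C to rt, dark
Reagents that add atoms: acetic anhydride, CC(=O)OC(C)=O
Why: DMAP-catalysed acetylation of the tertiary alcohol through the acetylpyridinium ion, which leaves the C12 centre and both alkene geometries untouched.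

## Compound list

1 | 2-bromoprop-2-en-1-ol | OCC(Br)=C | starting material
2 | ethynyltri(propan-2-yl)silane | C#C[Si](C(C)C)(C(C)C)C(C)C | starting material
3 | 2-methylidene-4-[tri(propan-2-yl)silyl]but-3-yn-1-ol | OCC(=C)C#C[Si](C(C)C)(C(C)C)C(C)C | intermediate
4 | [(2S)-2-{[tri(propan-2-yl)silyl]ethynyl}oxiran-2-yl]methanol | OC[C@@]1(C#C[Si](C(C)C)(C(C)C)C(C)C)CO1 | intermediate
5 | hept-1-yne | CCCCCC#C | starting material
6 | hept-1-yn-1-yllithium | [Li]C#CCCCCC | intermediate (not isolated)
7 | diethyl(hept-1-yn-1-yl)alumane | CC[Al](CC)C#CCCCCC | intermediate (not isolated)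
8 | (2S)-2-{[tri(propan-2-yl)silyl]ethynyl}dec-4-yne-1,2-diol | CCCCCC#CC[C@@](C#C[Si](C(C)C)(C(C)C)C(C)C)(O)CO | intermediate
9 | (2S,4Z)-2-{[tri(propan-2-yl)silyl]ethynyl}dec-4-ene-1,2-diol | CCCCC/C=C\C[C@@](C#C[Si](C(C)C)(C(C)C)C(C)C)(O)CO | intermediate
10 | (2S,4Z)-2-ethynyldec-4-ene-1,2-diol | CCCCC/C=C\C[C@@](C#C)(O)CO | intermediate
11 | methyl hex-5-ynoate | COC(=O)CCCC#C | starting material
12 | methyl (5E)-6-[chlorobis(cyclopentadienyl)zirconio]hex-5-enoate | COC(=O)CCC/C=C/[Zr](Cl)(C1C=CC=C1)C1C=CC=C1 | intermediate (not isolated)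
13 | methyl (5E)-6-iodohex-5-enoate | COC(=O)CCC/C=C/I | intermediate
14 | methyl (5E,9S,11Z)-9-hydroxy-9-(hydroxymethyl)heptadeca-5,11-dien-7-ynoate | CCCCC/C=C\C[C@@](C#C/C=C/CCCC(=O)OC)(O)CO | intermediate
15 | methyl (5E,7Z,9R,11Z)-9-hydroxy-9-(hydroxymethyl)-8-(tributylstannyl)heptadeca-5,7,11-trienoate | CCCCC/C=C\C[C@@](/C(=C/C=C/CCCC(=O)OC)[Sn](CCCC)(CCCC)CCCC)(O)CO | intermediate
16 | methyl (5E,7Z,9R,11Z)-8-(tributylstannyl)-9-[(triethylsilyl)oxy]-9-{[(triethylsilyl)oxy]methyl}heptadeca-5,7,11-trienoate | CCCCC/C=C\C[C@@](/C(=C/C=C/CCCC(=O)OC)[Sn](CCCC)(CCCC)CCCC)(O[Si](CC)(CC)CC)CO[Si](CC)(CC)CC | intermediate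
17 | alkoxydimethylsulfonium chloride of 16 (primary Et3Si group replaced by SMe2+, chloride counter-ion) | CCCCC/C=C\C[C@@](/C(=C/C=C/CCCC(=O)OC)[Sn](CCCC)(CCCC)CCCC)(O[Si](CC)(CC)CC)CO[S+](C)C.[Cl-] | intermediate (not isolated)
18 | methyl (5E,7Z,9R,11Z)-9-formyl-8-(tributylstannyl)-9-[(triethylsilyl)oxy]heptadeca-5,7,11-trienoate | CCCCC/C=C\C[C@@](/C(=C/C=C/CCCC(=O)OC)[Sn](CCCC)(CCCC)CCCC)(O[Si](CC)(CC)CC)C=O | intermediate
19 | ethyl 2-chloro-2-(diethoxyphosphoryl)acetate | CCOC(=O)C(Cl)P(=O)(OCC)OCC | starting material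
20 | 2-chloro-2-(diethoxyphosphoryl)acetic acid | OC(=O)C(Cl)P(=O)(OCC)OCC | intermediate
21 | 2-chloro-2-(diethoxyphosphoryl)acetyl chloride | ClC(=O)C(Cl)P(=O)(OCC)OCC | intermediate
22 | methyl (5E,7Z,9S,11Z)-8-[2-chloro-2-(diethoxyphosphoryl)acetyl]-9-formyl-9-[(triethylsilyl)oxy]heptadeca-5,7,11-trienoate (both epimers at the CHCl carbon) | CCCCC/C=C\C[C@@](/C(=C/C=C/CCCC(=O)OC)C(=O)C(Cl)P(=O)(OCC)OCC)(O[Si](CC)(CC)CC)C=O | intermediate (not isolated)
23 | methyl (5E,7Z)-7-[(5R)-3-chloro-5-[(2Z)-oct-2-en-1-yl]-2-oxo-5-[(triethylsilyl)oxy]cyclopent-3-en-1-ylidene]hept-5-enoate | CCCCC/C=C\C[C@@]1(O[Si](CC)(CC)CC)C=C(Cl)C(=O)/C1=C\C=C\CCCC(=O)OC | intermediate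
24 | methyl (5E,7Z)-7-[(5R)-3-chloro-5-hydroxy-5-[(2Z)-oct-2-en-1-yl]-2-oxocyclopent-3-en-1-ylidene]hept-5-enoate | CCCCC/C=C\C[C@@]1(O)C=C(Cl)C(=O)/C1=C\C=C\CCCC(=O)OC | intermediate
25 | methyl (5E,7Z)-7-[(5R)-5-(acetyloxy)-3-chloro-5-[(2Z)-oct-2-en-1-yl]-2-oxocyclopent-3-en-1-ylidene]hept-5-enoate | CCCCC/C=C\C[C@@]1(OC(C)=O)C=C(Cl)C(=O)/C1=C\C=C\CCCC(=O)OC | target

## Step count and risks

Total step count: 15. Longest linear sequence: 12 steps (steps 1–5, 7–10, 13–15).

**Step 13.** Transmetalation of the hindered, α-branched alkenylstannane may be slow, so that protodestannylation or decomposition of the acid chloride overtakes the coupling. The fallback sets out from 16. Iododestannylation (I2, CH2Cl2, 0 °C) should give methyl (5E,7Z,9R,11Z)-8-iodo-9-[(triethylsilyl)oxy]-9-{[(triethylsilyl)oxy]methyl}heptadeca-5,7,11-trienoate F1 with retention. Iodine–magnesium exchange (i-PrMgCl·LiCl, THF, −40 °C, which the methyl ester should survive) and acylation with 2-chloro-N-methoxy-N-methylacetamide should give the chloromethyl ketone methyl (5E,7Z,9S,11Z)-8-(chloroacetyl)-9-[(triethylsilyl)oxy]-9-{[(triethylsilyl)oxy]methyl}heptadeca-5,7,11-trienoate F2. Swern oxidation as in step 10 should give the keto aldehyde methyl (5E,7Z,9S,11Z)-8-(chloroacetyl)-9-formyl-9-[(triethylsilyl)oxy]heptadeca-5,7,11-trienoate F3. An intramolecular aldol condensation under amine–acid catalysis (dibenzylammonium trifluoroacetate, benzene, 50 °C), in which C10 is again the only enolisable position, closes the ring and comes back to the route at 23.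

**Step 8.** Coordination of the conjugated C5=C6 alkene to ruthenium may erode the regio- or stereoselectivity of the tin delivery. The fallback sets out from 10. Palladium-catalysed syn-distannylation of the terminal alkyne (Bu3SnSnBu3, Pd(PPh3)4, THF, 65 °C) should give (2R,4Z)-2-[(Z)-1,2-bis(tributylstannyl)ethenyl]dec-4-ene-1,2-diol F4. A site-selective Stille coupling of its unhindered terminal C–Sn bond with iodide 13 (Pd2(dba)3, AsPh3, CuI, DMF, rt) places C6 cis to the remaining tin and comes back to the route at 15.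

**Step 3.** The alane may attack the tertiary propargylic epoxide carbon, or the opening may be sluggish. The fallback sets out from 4. Silylation (t-BuMe2SiCl, imidazole, DMF) should give tert-butyl(dimethyl){[(2R)-2-{[tri(propan-2-yl)silyl]ethynyl}oxiran-2-yl]methoxy}silane F5. SN2 opening at the epoxide CH2 with hept-1-ynyllithium 6 and BF3·OEt2 (THF, −78 °C) should give (2S)-1-{[tert-butyl(dimethyl)silyl]oxy}-2-{[tri(propan-2-yl)silyl]ethynyl}dec-4-yn-2-ol F6. Lindlar semi-hydrogenation as in step 4 should give (2S,4Z)-1-{[tert-butyl(dimethyl)silyl]oxy}-2-{[tri(propan-2-yl)silyl]ethynyl}dec-4-en-2-ol F7. Bu4NF then removes both silyl groups and comes back to the route at 10.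

## Further compounds

F1 | step 13 | methyl (5E,7Z,9R,11Z)-8-iodo-9-[(triethylsilyl)oxy]-9-{[(triethylsilyl)oxy]methyl}heptadeca-5,7,11-trienoate | CCCCC/C=C\C[C@@](/C(I)=C/C=C/CCCC(=O)OC)(O[Si](CC)(CC)CC)CO[Si](CC)(CC)CC
F2 | step 13 | methyl (5E,7Z,9S,11Z)-8-(chloroacetyl)-9-[(triethylsilyl)oxy]-9-{[(triethylsilyl)oxy]methyl}heptadeca-5,7,11-trienoate | CCCCC/C=C\C[C@@](/C(=C/C=C/CCCC(=O)OC)C(=O)CCl)(O[Si](CC)(CC)CC)CO[Si](CC)(CC)CC
F3 | step 13 | methyl (5E,7Z,9S,11Z)-8-(chloroacetyl)-9-formyl-9-[(triethylsilyl)oxy]heptadeca-5,7,11-trienoate | CCCCC/C=C\C[C@@](/C(=C/C=C/CCCC(=O)OC)C(=O)CCl)(O[Si](CC)(CC)CC)C=O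
F4 | step 8 | (2R,4Z)-2-[(Z)-1,2-bis(tributylstannyl)ethenyl]dec-4-ene-1,2-diol | CCCCC/C=C\C[C@@](/C(=C/[Sn](CCCC)(CCCC)CCCC)[Sn](CCCC)(CCCC)CCCC)(O)CO
F5 | step 3 | tert-butyl(dimethyl){[(2R)-2-{[tri(propan-2-yl)silyl]ethynyl}oxiran-2-yl]methoxy}silane | CC(C)(C)[Si](C)(C)OC[C@@]1(C#C[Si](C(C)C)(C(C)C)C(C)C)CO1
F6 | step 3 | (2S)-1-{[tert-butyl(dimethyl)silyl]oxy}-2-{[tri(propan-2-yl)silyl]ethynyl}dec-4-yn-2-ol | CCCCCC#CC[C@@](C#C[Si](C(C)C)(C(C)C)C(C)C)(O)CO[Si](C)(C)C(C)(C)C
F7 | step 3 | (2S,4Z)-1-{[tert-butyl(dimethyl)silyl]oxy}-2-{[tri(propan-2-yl)silyl]ethynyl}dec-4-en-2-ol | CCCCC/C=C\C[C@@](C#C[Si](C(C)C)(C(C)C)C(C)C)(O)CO[Si](C)(C)C(C)(C)C
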